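Its constants were set for the occasion; no experiment stands behind them.

The vessel is a closed, stirred flask at one temperature, charged on two days.

- Saturday's: free monomer 0.50 M; initiator 10 mM; impurity 1.6 mM; time 4.0 h
- Monday's: free monomer 0.50 M; initiator 3.0 mM; impurity 1.6 mM; time 4.0 h

    free monomer + initiator → living end + monomer in chains (k1 = 0.057 M⁻¹ min⁻¹)
    free monomer + living end → monomer in chains + living end, rate k2*[living end]*[free monomer] (k2 = 1.4 M⁻¹ min⁻¹)
    initiator + impurity → spent initiator (k3 = 3700 M⁻¹ min⁻¹)

- which of the two ends with the longer chains by the average number of monomer units in a chain (chains begun, living or dead) ("neither" if they lie within 10%) (Saturday's / Monday's / neither)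
- average number of monomer units in a chain (chains begun, living or dead) at the end, Saturday's
- average number of monomer units in a chain (chains begun, living or dead) at the end, Monday's

- the average divides the monomer in chains by the number of chains begun, living and dead together
- run time (Saturday's): 4.0 h

Living ends consume the free monomer, so the concentration to find is that of the living ends, L. While L holds steady, free monomer falls exponentially at k2 times L, which is the usual pseudo-first-order case.

At the charged amounts, impurity takes initiator at 5.92 min⁻¹ per unit of initiator, while free monomer takes it at 0.0285 min⁻¹. So I strike the impurity off the initiator at once. Monday's working initiator E, the initiator charge minus the impurity charge, is 1.40 mM, and Saturday's is 8.40 mM. I take E as the final L, and as the number of chains begun.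

The first way counts E as living from the first minute. The part of the free monomer reacted is then 1 − exp(−k2·E·t), where t is the time. The average chain is the free monomer charge times that part, divided by E. This gives 56.0 for Saturday's and 134 for Monday's.

The second way allows for the start. At the charged free monomer, an initiator lasts on average τ = 1/(k1 × free monomer) = 35.1 min, so I run the same sum over t − τ. This gives 54.2 for Saturday's and 118 for Monday's.

The two ways part mainly on Monday's, and the first one cheats there: it lets chains grow on E living ends before those ends have been made. I commit to the second way, which puts the longer chains in Monday's.

The forecast, which differs slightly from mine on Saturday's, names Monday's, with 56 for Saturday's and 118 for Monday's, holding that “nearly all of what remains starts chains”.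

The simulation gives Monday's, with 56.1 for Saturday's and 119 for Monday's.

The gap between the two flasks comes from the difference in initiator charge: Monday's flask given Saturday's initiator ends at 56.1. Now carry Monday's E of 1.40 mM and the same τ to a reading of Monday's at 10 h. The sum gives 67.0% of the free monomer reacted and an average of 239. At that reading Monday's flask holds 33.0% of its charge as free monomer, and its average chain stands at 239.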